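Cuts: first the ester C–O bond at C1′, giving shikonin and 3-acetoxy-3-methylbutanoic acid. Then C3–C4, C1–C2 and C1–C8a of the quinone ring are cut together, giving an aryl(methoxy)carbene chromium complex, one of its CO ligands and a terminal alkyne.
Enabling feature: the quinone ring bears oxygen on C1 and C4 (para). Between them lies a C2=C3 unit with one substituent on C2 and H on C3, which maps onto CO carbon / alkyne / carbene carbon. The only stereocentre, C1′, is bonded directly to C2, so in the alkyne it is a propargylic carbinol carbon.
Rings: the C5–C8 benzenoid ring is bought as hydroquinone. The C1–C4 ring is closed onto it by one benzannulation that also brings in the whole side chain. Oxidation, desilylation and MOM removal then unveil the naphthazarin, and the acyl chain is joined last.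
Stereochemistry: C1′ (R) comes from a catalyst-controlled asymmetric transfer hydrogenation of an alkynyl ketone. No later step breaks a bond at C1′ and the last acylation is at oxygen, so R stays R.

Key step: step 8

Remark: positions follow 1,4-naphthoquinone numbering, with the side chain on C2 and its carbinol carbon as C1′. In the SMILES the carbonyl ligands are drawn as Cr=C=O and the η6 complex as dot-separated parts, for atom bookkeeping only.

Step 1
Reactants: 1 hydroquinone
Product: 2 1,4-bis(methoxymethoxy)benzene
Conditions: MOMCl (2.5 equiv), i-Pr2NEt (3 equiv), CH2Cl2, 0 °C → rt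
Reagents that add atoms: chloromethyl methyl ether (MOMCl), COCCl
Why: Williamson-type O-alkylation of both phenols with the very electrophilic chloromethyl ether gives the bis-acetal, which serves later as ortho-directing group and as a mask removable by mild acid.

Step 2
Reactants: 2 1,4-bis(methoxymethoxy)benzene; 3 chromium hexacarbonyl
Product: 6 pentacarbonyl{[2,5-bis(methoxymethoxy)phenyl](methoxy)methylidene}chromium(0), via aryllithium 4 (not isolated), via lithium acylchromate 5 (not isolated)
Conditions: n-BuLi (1.05 equiv), THF, 0 °C; Cr(CO)6, 0 °C → rt; evaporate; Me3OBF4, CH2Cl2, 0 °C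
Reagents that add atoms: trimethyloxonium tetrafluoroborate, C[O+](C)C.F[B-](F)(F)F
Why: This is the classical Fischer carbene synthesis, in which directed ortho-metalation beside a MOM ether (the four ring C–H are equivalent, so only one monolithio species can arise) is followed by addition of the aryllithium to a carbonyl ligand and O-methylation of the acylate with a Meerwein salt.

Step 3
Reactants: 7 4-methylpent-3-enoic acid
Product: 9 N-methoxy-N,4-dimethylpent-3-enamide, via acyl imidazolide 8 (not isolated)
Conditions: CDI, CH2Cl2, 0 °C → rt; MeNHOMe·HCl, rt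
Reagents that add atoms: N,O-dimethylhydroxylamine hydrochloride, CNOC.Cl
Why: Weinreb amide formation through an acyl imidazolide runs under nearly neutral conditions and so avoids the strong bases or acid chlorides that could move the β,γ-alkene into conjugation.

Step 4
Reactants: 9 N-methoxy-N,4-dimethylpent-3-enamide; 10 trimethylsilylacetylene
Product: 13 6-methyl-1-(trimethylsilyl)hept-5-en-1-yn-3-one, via lithium acetylide 11 (not isolated), via tetrahedral lithium adduct 12 (not isolated)
Conditions: 10, n-BuLi, THF, −78 °C; 9, −78 → −20 °C; cannulate into cold 1 M aq HCl/Et2O (0 °C)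
Reagents that add atoms: none
Why: In this Weinreb ketone synthesis the chelated tetrahedral adduct survives until the quench, so only one acetylide adds, and the inverse acidic quench protonates the released amine (no aza-Michael addition to the ynone) and never exposes the skipped enynone to base.

Step 5
Reactants: 13 6-methyl-1-(trimethylsilyl)hept-5-en-1-yn-3-one
Product: 14 (R)-6-methyl-1-(trimethylsilyl)hept-5-en-1-yn-3-ol
Conditions: Ru[(R,R)-TsDPEN](p-cymene) (preformed 16-electron amido complex, 1 mol %), i-PrOH, rt
Reagents that add atoms: none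
Why: In the Noyori asymmetric transfer hydrogenation of an alkynyl ketone the alkynyl group takes the place usually held by an aryl group in the six-membered transition state, so the (R,R) ligand should deliver hydride to the Si face and set C1′ as R, while the base-free catalyst leaves alkyne, alkene and the acidic CH2 alone.

Step 6
Reactants: 14 (R)-6-methyl-1-(trimethylsilyl)hept-5-en-1-yn-3-ol
Product: 15 (R)-3-(tert-butyldimethylsilyloxy)-6-methyl-1-(trimethylsilyl)hept-5-en-1-yne
Conditions: TBSCl, imidazole, DMF, rt
Reagents that add atoms: tert-butyldimethylsilyl chloride, CC(C)(C)[Si](C)(C)Cl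
Why: Imidazole-promoted O-silylation occurs at oxygen without touching the stereocentre, and placing it before the C-desilylation avoids handling the small, volatile free enynol.

Step 7
Reactants: 15 (R)-3-(tert-butyldimethylsilyloxy)-6-methyl-1-(trimethylsilyl)hept-5-en-1-yne
Product: 16 (R)-3-(tert-butyldimethylsilyloxy)-6-methylhept-5-en-1-yne
Conditions: K2CO3 (0.2 equiv), MeOH, rt
Reagents that add atoms: none
Why: Carbonate-catalysed protiodesilylation of the alkynyl C–Si bond in methanol is much faster than attack on the hindered TBS ether, and the etherified propargylic centre cannot epimerise under these conditions.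

Step 8
Reactants: 6 pentacarbonyl{[2,5-bis(methoxymethoxy)phenyl](methoxy)methylidene}chromium(0); 16 (R)-3-(tert-butyldimethylsilyloxy)-6-methylhept-5-en-1-yne
Product: 18 2-[(R)-1-(tert-butyldimethylsilyloxy)-4-methylpent-3-enyl]-4-methoxy-5,8-bis(methoxymethoxy)naphthalen-1-ol, via tricarbonylchromium naphthol complex 17 (not isolated)
Conditions: 6 (1.2 equiv), THF (degassed, ca. 0.2 M), 50 °C, Ar; then air, Et2O, rt
Reagents that add atoms: none
Why: Dötz benzannulation, a formal [3+2+1] union: thermal loss of one CO from 6, helped by transient chelation of the ortho MOM oxygen, lets alkyne 16 bind and insert with its CH terminus on the carbene carbon (C3–C4), after which a CO ligand migrates to the substituted carbon of the resulting vinylcarbene (C1–C2) and gives a chromium-bound aryl vinyl ketene. The only ring formed, C1–C2–C3–C4–C4a–C8a, closes by 6π electrocyclisation of this ketene onto the single free ortho carbon of the aryl group (C1–C8a), and enolisation leaves the 4-methoxy-1-naphthol as its Cr(CO)3 complex 17, from which air strips the metal. The closest known reaction type is the benzannulation of 2,5-dialkoxyphenyl(methoxy)carbene chromium complexes with terminal alkynes, propargylic silyl ethers among them, so this is an application of known chemistry to a new pair of partners. No lasting stereocentre is created, because C1′ is a spectator whose four bonds stay intact and the planar chirality of 17 disappears with the metal. The step needs six-ring phenol formation to win over indene, furan and cyclobutenone channels and over attack on the prenyl alkene; chromium with a methoxy aryl carbene, a terminal alkyne and THF at fairly high concentration favour CO insertion, while the alkene is trisubstituted and sits 1,5 to the alkyne, so cyclopropanation by the vinylcarbene carbon would have to build a bicyclo[2.1.0]pentane. Sterics place the bulky silyloxyalkyl group next to the new C1–OH, and the opposite orientation would do no harm, since the C5–C8 ring is symmetrically substituted and both naphthols give the same quinone in step 9.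

Step 9
Reactants: 18 2-[(R)-1-(tert-butyldimethylsilyloxy)-4-methylpent-3-enyl]-4-methoxy-5,8-bis(methoxymethoxy)naphthalen-1-ol
Product: 19 2-[(R)-1-(tert-butyldimethylsilyloxy)-4-methylpent-3-enyl]-5,8-bis(methoxymethoxy)-1,4-naphthoquinone
Conditions: PhI(OAc)2 (1.1 equiv), MeCN/H2O, 0 °C
Reagents that add atoms: water, O
Why: Hypervalent-iodine oxidation of a p-alkoxyphenol (ligand exchange at the free C1–OH, attack of water at C4, collapse of the hemiketal with loss of methanol) gives the quinone under nearly neutral conditions that spare MOM acetals, silyl ether and alkene, and the fully etherified ring cannot bind iodine(III).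

Step 10
Reactants: 19 2-[(R)-1-(tert-butyldimethylsilyloxy)-4-methylpent-3-enyl]-5,8-bis(methoxymethoxy)-1,4-naphthoquinone
Product: 20 2-[(R)-1-hydroxy-4-methylpent-3-enyl]-5,8-bis(methoxymethoxy)-1,4-naphthoquinone
Conditions: 48% aq HF, MeCN, 0 °C → rt (polyethylene flask)
Reagents that add atoms: none
Why: Fluoride-driven Si–O cleavage in a mildly acidic medium avoids the basic fluoride sources that degrade quinones, and because C1′ still sits on an electron-poor quinone ring that cannot tautomerise, its C–O bond should not ionise and the configuration is kept.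

Step 11
Reactants: 20 2-[(R)-1-hydroxy-4-methylpent-3-enyl]-5,8-bis(methoxymethoxy)-1,4-naphthoquinone
Product: 21 shikonin (5,8-dihydroxy-2-[(R)-1-hydroxy-4-methylpent-3-enyl]-1,4-naphthoquinone)
Conditions: 2 M aq HCl, THF, 0 °C → rt, Ar, dark, stopped at full conversion
Reagents that add atoms: none
Why: Acid-catalysed acetal hydrolysis of the two aryl MOM ethers is eased by the peri carbonyls that hydrogen-bond the liberated phenols, and water as the only nucleophile, low temperature and short contact are chosen so that the C1′ carbinol neither ionises nor adds to the prenyl alkene.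

Step 12
Reactants: 22 3-hydroxy-3-methylbutanoic acid
Product: 23 3-acetoxy-3-methylbutanoic acid
Conditions: AcCl (neat, excess), 0 °C → rt; evaporate; H2O/THF, rt
Reagents that add atoms: acetyl chloride, CC(=O)Cl
Why: O-acetylation of a tertiary carbinol in a hydroxy acid with neat acetyl chloride is a standard reaction type that needs no base able to trigger β-elimination, and the aqueous stir returns any acyl exchange at the carboxyl group to the free acid.

Step 13
Reactants: 21 shikonin; 23 3-acetoxy-3-methylbutanoic acid
Product: 24 (R)-1-(5,8-dihydroxy-1,4-dioxo-1,4-dihydronaphthalen-2-yl)-4-methylpent-3-enyl 3-acetoxy-3-methylbutanoate (β-acetoxyisovalerylshikonin)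
Conditions: DCC (1.5 equiv), DMAP (0.2 equiv), CH2Cl2, 0 °C → rt, Ar, dark
Reagents that add atoms: none
Why: Steglich esterification, the usual way of acylating shikonin, should take only the side-chain carbinol because both phenols are tied up in strong hydrogen bonds to the quinone carbonyls, it proceeds at oxygen with retention at C1′, and catalytic DMAP at low temperature limits E1cB loss of acetate from the activated acid.

Compound list
1 | hydroquinone | Oc1ccc(O)cc1 | starting material
2 | 1,4-bis(methoxymethoxy)benzene | COCOc1ccc(OCOC)cc1 | intermediate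
3 | chromium hexacarbonyl | O=C=[Cr](=C=O)(=C=O)(=C=O)(=C=O)=C=O | starting material
4 | 2,5-bis(methoxymethoxy)phenyllithium | [Li]c1cc(OCOC)ccc1OCOC | intermediate
5 | lithium pentacarbonyl[2,5-bis(methoxymethoxy)benzoyl]chromate | [Li+].[O-]C(=[Cr](=C=O)(=C=O)(=C=O)(=C=O)=C=O)c1cc(OCOC)ccc1OCOC | intermediate
6 | pentacarbonyl{[2,5-bis(methoxymethoxy)phenyl](methoxy)methylidene}chromium(0) | COC(=[Cr](=C=O)(=C=O)(=C=O)(=C=O)=C=O)c1cc(OCOC)ccc1OCOC | intermediate
7 | 4-methylpent-3-enoic acid | CC(C)=CCC(=O)O | starting material
8 | 1-(imidazol-1-yl)-4-methylpent-3-en-1-one | CC(C)=CCC(=O)n1ccnc1 | intermediate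
9 | N-methoxy-N,4-dimethylpent-3-enamide | CC(C)=CCC(=O)N(C)OC | intermediate
10 | trimethylsilylacetylene | C[Si](C)(C)C#C | starting material
11 | lithium (trimethylsilyl)acetylide | C[Si](C)(C)C#C[Li] | intermediate
12 | lithium 3-[methoxy(methyl)amino]-6-methyl-1-(trimethylsilyl)hept-5-en-1-yn-3-olate | C[Si](C)(C)C#CC([O-])(CC=C(C)C)N(C)OC.[Li+] | intermediate
13 | 6-methyl-1-(trimethylsilyl)hept-5-en-1-yn-3-one | C[Si](C)(C)C#CC(=O)CC=C(C)C | intermediate
14 | (R)-6-methyl-1-(trimethylsilyl)hept-5-en-1-yn-3-ol | C[Si](C)(C)C#C[C@H](O)CC=C(C)C | intermediate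
15 | (R)-3-(tert-butyldimethylsilyloxy)-6-methyl-1-(trimethylsilyl)hept-5-en-1-yne | C[Si](C)(C)C#C[C@H](O[Si](C)(C)C(C)(C)C)CC=C(C)C | intermediate
16 | (R)-3-(tert-butyldimethylsilyloxy)-6-methylhept-5-en-1-yne | C#C[C@H](O[Si](C)(C)C(C)(C)C)CC=C(C)C | intermediate
17 | tricarbonyl(η6-naphthol 18)chromium(0), metal on the newly formed ring | COc1cc([C@H](O[Si](C)(C)C(C)(C)C)CC=C(C)C)c(O)c2c(OCOC)ccc(OCOC)c12.[Cr].[C-]#[O+].[C-]#[O+].[C-]#[O+] | intermediate
18 | 2-[(R)-1-(tert-butyldimethylsilyloxy)-4-methylpent-3-enyl]-4-methoxy-5,8-bis(methoxymethoxy)naphthalen-1-ol | COc1cc([C@H](O[Si](C)(C)C(C)(C)C)CC=C(C)C)c(O)c2c(OCOC)ccc(OCOC)c12 | intermediate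
19 | 2-[(R)-1-(tert-butyldimethylsilyloxy)-4-methylpent-3-enyl]-5,8-bis(methoxymethoxy)-1,4-naphthoquinone | O=C1C=C([C@H](O[Si](C)(C)C(C)(C)C)CC=C(C)C)C(=O)c2c(OCOC)ccc(OCOC)c12 | intermediate
20 | 2-[(R)-1-hydroxy-4-methylpent-3-enyl]-5,8-bis(methoxymethoxy)-1,4-naphthoquinone | O[C@H](CC=C(C)C)C1=CC(=O)c2c(OCOC)ccc(OCOC)c2C1=O | intermediate
21 | shikonin | O[C@H](CC=C(C)C)C1=CC(=O)c2c(O)ccc(O)c2C1=O | intermediate
22 | 3-hydroxy-3-methylbutanoic acid | CC(C)(O)CC(=O)O | starting material
23 | 3-acetoxy-3-methylbutanoic acid | CC(=O)OC(C)(C)CC(=O)O | intermediate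
24 | (R)-β-acetoxyisovalerylshikonin | CC(=O)OC(C)(C)CC(=O)O[C@H](CC=C(C)C)C1=CC(=O)c2c(O)ccc(O)c2C1=O | target

Total step count: 13.
Longest linear sequence: 10 steps (steps 3–11 and 13, from 4-methylpent-3-enoic acid 7).

Steps most likely to fail

Step 8 (benzannulation). The vinylcarbene or ketene stage may be diverted into five-membered-ring or non-carbonylated channels. The terminal alkyne may oligomerise at the metal, and the chelated form of the carbene complex may take up alkyne slowly. The electron-rich naphthol may also be lost by oxidation during demetalation.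
The fallback sets out from 9 and returns at 21, making the C2–C1′ bond on a preformed naphthalene instead.
- Commercial naphthazarin F1 is O-methylated (MeI, Ag2O, CH2Cl2) to 5,8-dimethoxy-1,4-naphthoquinone F2.
- F2 is reduced with aqueous Na2S2O4 to 5,8-dimethoxynaphthalene-1,4-diol F3, which is protected (NaH, MOMCl, DMF) as 1,4-dimethoxy-5,8-bis(methoxymethoxy)naphthalene F4.
- MOM-directed lithiation (n-BuLi, THF, 0 °C) gives 5,8-dimethoxy-1,4-bis(methoxymethoxy)naphthalen-2-yllithium F5.
- Weinreb amide 9 acylates F5 to 1-[5,8-dimethoxy-1,4-bis(methoxymethoxy)naphthalen-2-yl]-4-methylpent-3-en-1-one F6.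
- (+)-DIP-Cl (THF, −25 °C) should reduce this aryl ketone to (R)-1-[5,8-dimethoxy-1,4-bis(methoxymethoxy)naphthalen-2-yl]-4-methylpent-3-en-1-ol F7.
- Ceric ammonium nitrate in aqueous MeCN at 0 °C should oxidise the unsubstituted dimethoxy ring, as is usual for 1-hydroxyalkyl-substituted tetraalkoxynaphthalenes, to 6-[(R)-1-hydroxy-4-methylpent-3-enyl]-5,8-bis(methoxymethoxy)-1,4-naphthoquinone F8.
- Acetal hydrolysis under the conditions of step 11 gives the 6-substituted naphthazarin, which is the rapidly equilibrating tautomer of shikonin 21.

Step 5 (reduction of the skipped enynone). The alkene may drift into conjugation with the ynone, either on the basic amido catalyst or already while 13 is handled. Facial selectivity may be incomplete, because the two ketone substituents differ more in electronics than in size.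
The fallback sets out from 10 and returns at 15. It avoids the ketone and installs the prenyl terminus last.
- Acetylide 11, made from 10 as in step 4, is formylated with DMF to 3-(trimethylsilyl)propynal F9.
- Brown allylation with the B-allyldiisopinocampheylborane antipode derived from (−)-α-pinene (Et2O, −78 °C, perborate work-up) should give (R)-1-(trimethylsilyl)hex-5-en-1-yn-3-ol F10 through the usual closed chair transition state.
- TBSCl/imidazole gives (R)-3-(tert-butyldimethylsilyloxy)-1-(trimethylsilyl)hex-5-en-1-yne F11.
- Cross metathesis with excess 2-methyl-2-butene (second-generation Grubbs catalyst, CH2Cl2, 40 °C) converts the vinyl group into the trisubstituted alkene of 15. The silyl-capped alkyne is expected to stay out of the metathesis.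

Step 11 (unmasking of the naphthazarin). As soon as the naphthazarin is free, acid may ionise C1′. That erodes the configuration and allows the carbinol oxygen to close onto the prenyl alkene. Gentler conditions may instead stall after the first acetal.
The fallback sets out from 20 and returns at 24, reversing the order of acylation and unmasking.
- Alcohol 20 is esterified with acid 23 (DCC, DMAP, CH2Cl2, 0 °C) to (R)-1-[5,8-bis(methoxymethoxy)-1,4-dioxo-1,4-dihydronaphthalen-2-yl]-4-methylpent-3-enyl 3-acetoxy-3-methylbutanoate F12.
- In F12 no free carbinol is left to cyclise. The two MOM ethers are then hydrolysed (2 M aq HCl, THF, 0 °C → rt) to give target 24 directly, bypassing free shikonin.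

Further compounds
F1 | step 8 | naphthazarin (5,8-dihydroxy-1,4-naphthoquinone, bought) | O=C1C=CC(=O)c2c(O)ccc(O)c12
F2 | step 8 | 5,8-dimethoxy-1,4-naphthoquinone | COc1ccc(OC)c2c1C(=O)C=CC2=O
F3 | step 8 | 5,8-dimethoxynaphthalene-1,4-diol | COc1ccc(OC)c2c(O)ccc(O)c12
F4 | step 8 | 1,4-dimethoxy-5,8-bis(methoxymethoxy)naphthalene | COCOc1ccc(OCOC)c2c(OC)ccc(OC)c12
F5 | step 8 | 5,8-dimethoxy-1,4-bis(methoxymethoxy)naphthalen-2-yllithium | [Li]c1cc(OCOC)c2c(OC)ccc(OC)c2c1OCOC
F6 | step 8 | 1-[5,8-dimethoxy-1,4-bis(methoxymethoxy)naphthalen-2-yl]-4-methylpent-3-en-1-one | CC(C)=CCC(=O)c1cc(OCOC)c2c(OC)ccc(OC)c2c1OCOC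
F7 | step 8 | (R)-1-[5,8-dimethoxy-1,4-bis(methoxymethoxy)naphthalen-2-yl]-4-methylpent-3-en-1-ol | O[C@H](CC=C(C)C)c1cc(OCOC)c2c(OC)ccc(OC)c2c1OCOC
F8 | step 8 | 6-[(R)-1-hydroxy-4-methylpent-3-enyl]-5,8-bis(methoxymethoxy)-1,4-naphthoquinone | O[C@H](CC=C(C)C)c1cc(OCOC)c2C(=O)C=CC(=O)c2c1OCOC
F9 | step 5 | 3-(trimethylsilyl)propynal | C[Si](C)(C)C#CC=O
F10 | step 5 | (R)-1-(trimethylsilyl)hex-5-en-1-yn-3-ol | C[Si](C)(C)C#C[C@H](O)CC=C
F11 | step 5 | (R)-3-(tert-butyldimethylsilyloxy)-1-(trimethylsilyl)hex-5-en-1-yne | C[Si](C)(C)C#C[C@H](O[Si](C)(C)C(C)(C)C)CC=C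
F12 | step 11 | (R)-1-[5,8-bis(methoxymethoxy)-1,4-dioxo-1,4-dihydronaphthalen-2-yl]-4-methylpent-3-enyl 3-acetoxy-3-methylbutanoate | CC(=O)OC(C)(C)CC(=O)O[C@H](CC=C(C)C)C1=CC(=O)c2c(OCOC)ccc(OCOC)c2C1=O
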